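The constants of this reaction are not given to me, so I read two kinds from the earlier runs, and with them I reckon how much target each flask holds at the end.

| flask | starting material | reagent | temperature | remark | time |
|---|---|---|---|---|---|
| summer | 0.024 M | 0.0264 M | 65 °C | run made earlier |  |
| autumn | 0.024 M | 0.013 M | 80 °C | run made earlier |  |
| noon | 0.024 M | 0.020 M | 65 °C | run made earlier |  |
| spring | 0.036 M | 0.0264 M | 80 °C | run made earlier |  |
| alpha | 0.024 M | 0.0264 M (fed, over 15 min) | 80 °C | all else is in the flask from the start; the feed brings no volume worth counting | 40 min |
| theta | 0.024 M | 0.0264 M |  | everything together at the start at 60 °C, warmed to 80 °C at 15 min | 40 min |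
| epsilon | 0.024 M | 0.0264 M | 80 °C | everything together at the start | 40 min |
| zeta | 0.024 M | 0.0264 M (fed, over 15 min) |  | the addition at 60 °C, then warmed to 80 °C; the feed brings no volume worth counting | 40 min |

| run | time / min | target / % |
|---|---|---|
| summer | 12.0 | 4 |
| summer | 25.0 | 11 |
| summer | 40.0 | 13 |
| summer | 50.0 | 14 |
| summer | 60.0 | 18 |
| summer | 80.0 | 20 |
| autumn | 1.50 | 6 |
| autumn | 5.00 | 15 |
| autumn | 8.00 | 23 |
| autumn | 12.0 | 28 |
| autumn | 20.0 | 44 |
| autumn | 25.0 | 47 |
| noon | 8.00 | 4 |
| noon | 15.0 | 7 |
| noon | 25.0 | 11 |
| noon | 30.0 | 12 |
| noon | 40.0 | 14 |
| noon | 50.0 | 18 |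
| spring | 5.00 | 12 |
| spring | 10.0 | 23 |
| spring | 15.0 | 29 |
| spring | 20.0 | 33 |
| spring | 25.0 | 39 |

(standard deviation of a reading: 1.5 percentage points)

1. the flask that comes out highest in amount of target, in percent of the starting material charged, or "all alike" when all lie within 1.5 percentage points (alpha / theta / epsilon / zeta / all alike)
2. target at the end, in percent of the starting material charged, alpha
3. target at the end, in percent of the starting material charged, theta
4. target at the end, in percent of the starting material charged, epsilon
5. target at the end, in percent of the starting material charged, zeta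

The autumn run gains 15% in its first 5.00 min, so I read target as made at 0.0300 min⁻¹. Yet autumn, with reagent at half the charge used in spring and with less starting material, holds more target at 25.0 min than spring, so, although these two runs differ in both settings, I take it that reagent carries starting material off another way. I call the pull the rate at which starting material goes by both ways, and the target share, or selectivity, is making over pull. In my reckoning, at one temperature and one reagent level, target is share times (the part of the charge consumed). I first treat the run as finished, put that answer back in, and go round again.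

For spring, the pull goes 0.0769 min⁻¹, 0.0657 min⁻¹, 0.0620 min⁻¹, which makes the share 48.4%. Autumn gives a pull of 0.0459 min⁻¹. At 65 °C, summer gives making of 0.00440 min⁻¹ and a pull of 0.0169 min⁻¹, so its share is 26.1%, less than spring's.

As times, from fastest to slowest, the ladder reads 16.1 min for the hot pull at full reagent, 21.8 min at half reagent, 33.3 min for hot making, 59.2 min for the cold pull and 227 min for cold making. Hot, the 40 min of a flask is longer than the time of spring's pull. At 65 °C the 15 min of a hold is shorter than both summer times, and the pull is faster than making.

So I reckon epsilon at 44.3%. For alpha I take autumn's pull during the feed, which leaves 50.2% in my reckoning, then spring's, which gives 51.6%. Theta, with summer standing in for its cold hold, gives 35.4%. Zeta, with the cold side pull halved, gives 38.6%.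

My reckoning puts alpha highest. The forecast also picks alpha, with 57%, 44%, 54% and 45% for alpha, theta, epsilon and zeta, holding that “low reagent may help slightly”. It stands higher than my reckoning on epsilon.

The flasks give 53.4% for alpha, 34.8% for theta, 45.6% for epsilon and 37.2% for zeta, so alpha comes out highest. Alpha ends with 9.65% side product B, less than epsilon's 15.3%.

    reagent + intermediate B → side product A (k = 0.530 M⁻¹ min⁻¹, Ea = 81.0 kJ mol⁻¹)
    intermediate B → side product B (k = 0.0420 min⁻¹, Ea = 105 kJ mol⁻¹)
    starting material + reagent ⇌ intermediate A (K = 67.0 M⁻¹, k = 2.80 M⁻¹ min⁻¹, Ea = 52.0 kJ mol⁻¹, ΔH = −39.0 kJ mol⁻¹)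
    starting material → target (k = 0.0330 min⁻¹, Ea = 117 kJ mol⁻¹)
    intermediate A → intermediate B (k = 0.0400 min⁻¹, Ea = 105 kJ mol⁻¹)
    (constants at 80 °C)

Put to use again, the two pulls leave 10.7% of the starting material in alpha at the end, and the flask holds 12.0%. Stopped at 25 min, alpha comes to 43.8% by the same share, and that flask holds 45.2% target.

The earlier runs and the new flask come from a simulation from invented constants; scatter was added.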